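C1 is the ring carbon bearing the side chain, C4 bears CH2OH, C8 and C12 bear the methyls, and C15 is the carbinol carbon; the 14-membered ring, the only ring, is closed last at C12–C13 by an intramolecular B-alkyl Suzuki coupling of alkenyl iodide 20.
20 comes from aldehyde 19 by Z-selective iodo-olefination; 19 comes from a chiral-diol-catalysed anti-allylboration of sulcatone 17 with allylboronate 16, which forms C1–C15 and both stereocentres.
16 comes from dienyl silyl ether 13 by cross-metathesis to allylic acetate 15 and allylic borylation.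
13 (C3=C4 olefin with its CH2O group) comes from a three-component carbomagnesiation of propargyl alcohol 7 with the Grignard reagent of bromide 6 and allyl bromide 8.
6 (C7=C8 E olefin) comes from 2,3-dihydrofuran 1 and bromo acetal 2 by alkylation and nickel-catalysed ring-opening methylation.

Assumption: the (S) enantiomer of 3,3'-dibromo-BINOL is taken to give the (11S,12R) adduct 19 [(1R,15R) in the target]; this sense is extrapolated from aryl methyl ketones, and if the mirror image forms, the (R) catalyst is used with nothing else changed.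

Step 1
Reactants: 1 2,3-dihydrofuran; 2 3-bromo-1,1-dimethoxypropane
Product: 4 5-(3,3-dimethoxypropyl)-2,3-dihydrofuran, via 5-lithio-2,3-dihydrofuran 3 (not isolated)
Conditions: t-BuLi, THF, −78 → 0 °C; then 2, DMPU, −30 → 23 °C
Reagents that add atoms: none
Why: Oxygen-directed α-lithiation of the cyclic enol ether and SN2 alkylation of the alkenyllithium by the primary bromide (Kocienski dihydrofuran alkylation); no stereocentre is formed.

Step 2
Reactants: 4 5-(3,3-dimethoxypropyl)-2,3-dihydrofuran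
Product: 5 (3E)-7,7-dimethoxy-4-methylhept-3-en-1-ol
Conditions: MeMgBr (3 equiv), NiCl2(PPh3)2 (5 mol %), toluene, 80 °C; aq. NH4Cl
Reagents that add atoms: methylmagnesium bromide, C[Mg]Br
Why: Wenkert–Kocienski coupling, in which zerovalent nickel inserts into the alkenyl C–O bond and methyl replaces oxygen with retention, so the acetal chain ends trans to the CH2CH2OH arm (E) and the acetal is untouched.

Step 3
Reactants: 5 (3E)-7,7-dimethoxy-4-methylhept-3-en-1-ol
Product: 6 (4E)-7-bromo-1,1-dimethoxy-4-methylhept-4-ene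
Conditions: CBr4, PPh3, pyridine, CH2Cl2, 0 °C
Reagents that add atoms: tetrabromomethane, BrC(Br)(Br)Br
Why: Appel bromination of the primary alcohol; pyridine buffers traces of HBr so that the acetal and the olefin geometry survive.

Step 4
Reactants: 6 (4E)-7-bromo-1,1-dimethoxy-4-methylhept-4-ene; 7 prop-2-yn-1-ol; 8 3-bromoprop-1-ene (allyl bromide)
Product: 13 triethyl{[(2Z)-2-[(3E)-7,7-dimethoxy-4-methylhept-3-en-1-yl]hexa-2,5-dien-1-yl]oxy}silane, via Grignard reagent 9 (not isolated), via bromomagnesium propynolate 10 (not isolated), via alkenylmagnesium chelate 11 (not isolated), via bromomagnesium dienolate 12 (not isolated)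
Conditions: 6, Mg, THF, 40 °C; 7, EtMgBr (1.0 equiv), THF, 0 °C; combine, CuI (15 mol %), 0 → 23 °C; then 8, 0 → 23 °C; then Et3SiCl, imidazole, DMF, 23 °C
Reagents that add atoms: chlorotriethylsilane, CC[Si](Cl)(CC)CC
Why: Copper-catalysed anti-carbomagnesiation of the propargylic alkoxide (Duboudin–Jousseaume reaction) puts the alkyl group on the internal carbon and holds magnesium on the terminal carbon cis to the alkoxide in a five-membered chelate, so allylation with retention places the allyl carbon cis to CH2O (2Z), and the alkoxide is silylated in the same flask.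

Step 5
Reactants: 13 triethyl{[(2Z)-2-[(3E)-7,7-dimethoxy-4-methylhept-3-en-1-yl]hexa-2,5-dien-1-yl]oxy}silane; 14 (2Z)-but-2-ene-1,4-diyl diacetate
Product: 15 (2E,5Z,9E)-13,13-dimethoxy-10-methyl-6-{[(triethylsilyl)oxy]methyl}trideca-2,5,9-trien-1-yl acetate
Conditions: 14 (3 equiv), RuCl2(H2IMes)(=CH-C6H4-2-OiPr) (second-generation Hoveyda–Grubbs catalyst, 4 mol %), 1,4-benzoquinone (10 mol %), CH2Cl2, 40 °C
Reagents that add atoms: none
Why: Olefin cross-metathesis in which only the monosubstituted vinyl group reacts (the trisubstituted olefins are inert), giving mainly the E allylic acetate; the minor Z isomer converges in step 6.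

Step 6
Reactants: 15 (2E,5Z,9E)-13,13-dimethoxy-10-methyl-6-{[(triethylsilyl)oxy]methyl}trideca-2,5,9-trien-1-yl acetate
Product: 16 2-[(2E,5Z,9E)-13,13-dimethoxy-10-methyl-6-{[(triethylsilyl)oxy]methyl}trideca-2,5,9-trien-1-yl]-1,3,2-dioxaborinane
Conditions: bis(1,3-propanediolato)diboron (1.1 equiv), Pd2(dba)3 (2.5 mol %), DMSO, 50 °C; aqueous work-up, used at once
Reagents that add atoms: bis(1,3-propanediolato)diboron, B1(OCCCO1)B1OCCCO1
Why: Miyaura allylic borylation, in which zerovalent palladium ionises the acetate and the η3-allyl intermediate is borylated at the unhindered terminus, giving the linear E allylboronate from either olefin isomer.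

Step 7
Reactants: 16 2-[(2E,5Z,9E)-13,13-dimethoxy-10-methyl-6-{[(triethylsilyl)oxy]methyl}trideca-2,5,9-trien-1-yl]-1,3,2-dioxaborinane; 17 6-methylhept-5-en-2-one (sulcatone)
Product: 19 (4E,8Z,11S,12R)-11-ethenyl-12-hydroxy-8-(hydroxymethyl)-4,12,16-trimethylheptadeca-4,8,15-trienal, via borate ester 18 (not isolated)
Conditions: 17 (3 equiv), (S)-3,3'-Br2-BINOL (10 mol %), t-BuOH (2 equiv), 4 Å MS, toluene, 23 °C; then 1 M HCl, THF, 23 °C
Reagents that add atoms: water, O
Why: Proposed new method: chiral-diol-catalysed allylboration of an unactivated methyl n-alkyl ketone with a functionalised γ-alkyl (E)-allyl-1,3,2-dioxaborinane; the BINOL opens the dioxaborinane to a more Lewis-acidic mixed aryl boronate, and addition runs through a closed chair (Zimmerman–Traxler) transition state with the ketone methyl axial and both the homoprenyl chain and the γ-substituent equatorial, which gives the anti adduct and sets both stereocentres in one C–C bond formation, with t-BuOH releasing the catalyst and the acidic work-up cleaving the borate, the silyl ether and the acetal; the closest known reaction type is the 3,3'-dibromo-BINOL-catalysed allyl- and crotylboration of aryl methyl ketones with allyl dioxaborinanes or allylboronic acids, and what is new is the methyl-versus-CH2 discrimination on a dialkyl ketone together with a γ-substituent that carries a skipped diene.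

Step 8
Reactants: 19 (4E,8Z,11S,12R)-11-ethenyl-12-hydroxy-8-(hydroxymethyl)-4,12,16-trimethylheptadeca-4,8,15-trienal
Product: 20 (2Z,5S,6R)-5-ethenyl-2-[(3E,7Z)-8-iodo-4-methylnona-3,7-dien-1-yl]-6,10-dimethylundeca-2,9-diene-1,6-diol
Conditions: EtPPh3I, n-BuLi, THF, 0 °C; I2, −78 °C; NaN(SiMe3)2, −78 °C; then 19, −78 → −20 °C (4 equiv ylide)
Reagents that add atoms: ethyltriphenylphosphonium iodide, CC[P+](c1ccccc1)(c1ccccc1)c1ccccc1.[I-]; iodine, II
Why: Stork–Zhao-type Wittig olefination with the α-iodo ylide Ph3P=C(I)CH3 gives the (Z)-2-iodo-2-alkene (iodine cis to the chain) under kinetic control; the excess ylide covers the two free hydroxyls, and the stereocentres are not touched.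

Step 9
Reactants: 20 (2Z,5S,6R)-5-ethenyl-2-[(3E,7Z)-8-iodo-4-methylnona-3,7-dien-1-yl]-6,10-dimethylundeca-2,9-diene-1,6-diol
Product: 22 (2R)-2-[(1R,3Z,7E,11Z)-4-(hydroxymethyl)-8,12-dimethylcyclotetradeca-3,7,11-trien-1-yl]-6-methylhept-5-en-2-ol, via alkylborane 21 (not isolated)
Conditions: 9-BBN (3.5 equiv), THF, 0 → 23 °C; then slow addition to Pd(dppf)Cl2 (20 mol %), AsPh3, Cs2CO3, DMF/THF/H2O, 50 °C, 2 mM
Reagents that add atoms: none
Why: 9-BBN hydroborates only the monosubstituted vinyl group, and the intramolecular B-alkyl Suzuki–Miyaura coupling with the alkenyl iodide closes the 14-membered ring with retention of the Z olefin geometry, leaving both stereocentres unchanged.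

Compound list
1 | 2,3-dihydrofuran | C1=COCC1 | starting material
2 | 3-bromo-1,1-dimethoxypropane | COC(OC)CCBr | starting material
3 | 5-lithio-2,3-dihydrofuran (not isolated) | [Li]C1=CCCO1 | intermediate
4 | 5-(3,3-dimethoxypropyl)-2,3-dihydrofuran | COC(OC)CCC1=CCCO1 | intermediate
5 | (3E)-7,7-dimethoxy-4-methylhept-3-en-1-ol | OCC/C=C(\C)CCC(OC)OC | intermediate
6 | (4E)-7-bromo-1,1-dimethoxy-4-methylhept-4-ene | BrCC/C=C(\C)CCC(OC)OC | intermediate
7 | prop-2-yn-1-ol | C#CCO | starting material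
8 | 3-bromoprop-1-ene (allyl bromide) | C=CCBr | starting material
9 | [(3E)-7,7-dimethoxy-4-methylhept-3-en-1-yl]magnesium bromide (not isolated) | Br[Mg]CC/C=C(\C)CCC(OC)OC | intermediate
10 | bromomagnesium prop-2-yn-1-olate (not isolated) | C#CCO[Mg]Br | intermediate
11 | 4-[(3E)-7,7-dimethoxy-4-methylhept-3-en-1-yl]-2,5-dihydro-1,2-oxamagnesole, the cyclic alkenylmagnesium alkoxide (not isolated) | COC(OC)CC/C(C)=C/CCC1=C[Mg]OC1 | intermediate
12 | bromomagnesium (2Z)-2-[(3E)-7,7-dimethoxy-4-methylhept-3-en-1-yl]hexa-2,5-dien-1-olate (not isolated) | Br[Mg]OC/C(CC/C=C(\C)CCC(OC)OC)=C\CC=C | intermediate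
13 | triethyl{[(2Z)-2-[(3E)-7,7-dimethoxy-4-methylhept-3-en-1-yl]hexa-2,5-dien-1-yl]oxy}silane | CC[Si](CC)(CC)OC/C(CC/C=C(\C)CCC(OC)OC)=C\CC=C | intermediate
14 | (2Z)-but-2-ene-1,4-diyl diacetate | CC(=O)OC/C=C\COC(C)=O | starting material
15 | (2E,5Z,9E)-13,13-dimethoxy-10-methyl-6-{[(triethylsilyl)oxy]methyl}trideca-2,5,9-trien-1-yl acetate | CC(=O)OC/C=C/C/C=C(\CO[Si](CC)(CC)CC)CC/C=C(\C)CCC(OC)OC | intermediate
16 | 2-[(2E,5Z,9E)-13,13-dimethoxy-10-methyl-6-{[(triethylsilyl)oxy]methyl}trideca-2,5,9-trien-1-yl]-1,3,2-dioxaborinane | B1(OCCCO1)C/C=C/C/C=C(\CO[Si](CC)(CC)CC)CC/C=C(\C)CCC(OC)OC | intermediate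
17 | 6-methylhept-5-en-2-one (sulcatone) | CC(=O)CCC=C(C)C | starting material
18 | 1,3,2-dioxaborinan-2-yl borate ester of the tertiary alkoxide adduct, still carrying the triethylsilyl ether and the dimethyl acetal (not isolated) | CC(C)=CCC[C@@](C)(OB1OCCCO1)[C@H](C=C)C/C=C(\CO[Si](CC)(CC)CC)CC/C=C(\C)CCC(OC)OC | intermediate
19 | (4E,8Z,11S,12R)-11-ethenyl-12-hydroxy-8-(hydroxymethyl)-4,12,16-trimethylheptadeca-4,8,15-trienal | CC(C)=CCC[C@@](C)(O)[C@H](C=C)C/C=C(\CO)CC/C=C(\C)CCC=O | intermediate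
20 | (2Z,5S,6R)-5-ethenyl-2-[(3E,7Z)-8-iodo-4-methylnona-3,7-dien-1-yl]-6,10-dimethylundeca-2,9-diene-1,6-diol | CC(C)=CCC[C@@](C)(O)[C@H](C=C)C/C=C(\CO)CC/C=C(\C)CC/C=C(/C)I | intermediate
21 | 9-alkyl-9-borabicyclo[3.3.1]nonane from anti-Markovnikov hydroboration of the vinyl group of 20 (not isolated) | CC(C)=CCC[C@@](C)(O)[C@H](CCB1C2CCCC1CCC2)C/C=C(\CO)CC/C=C(\C)CC/C=C(/C)I | intermediate
22 | (2R)-2-[(1R,3Z,7E,11Z)-4-(hydroxymethyl)-8,12-dimethylcyclotetradeca-3,7,11-trien-1-yl]-6-methylhept-5-en-2-ol | CC(C)=CCC[C@@](C)(O)[C@H]1C/C=C(\CO)CC/C=C(\C)CC/C=C(/C)CC1 | target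

Total step count: 9. Longest linear sequence: 9 steps (1 → 22; sulcatone 17 enters at step 7).

Steps most likely to fail

Step 7 (the proposed new step). The catalyst may not tell the ketone methyl from the primary alkyl chain well enough, giving low dr and er, or the γ-substituted boronate may add too slowly. The fallback uses known chemistry and sets out from bromide 6 (through 9, 10 and 11) together with commercial nerol. Sharpless epoxidation of nerol (Ti(OiPr)4, L-(+)-diethyl tartrate, t-BuOOH, −20 °C) gives [(2S,3R)-3-methyl-3-(4-methylpent-3-en-1-yl)oxiran-2-yl]methanol F5. CH2=CHMgBr with CuI opens it at the secondary carbon with inversion to (2R,3R)-2-ethenyl-3,7-dimethyloct-6-ene-1,3-diol F6. I2/PPh3/imidazole then gives (3S,4R)-3-(iodomethyl)-4,8-dimethylnona-1,7-dien-4-ol F7, and Et3SiOSO2CF3/2,6-lutidine gives its triethylsilyl ether F8. In parallel, chelate 11 is quenched with I2 instead of 8 and silylated to triethyl{[(2Z)-3-iodo-2-[(3E)-7,7-dimethoxy-4-methylhept-3-en-1-yl]prop-2-en-1-yl]oxy}silane F9. F8 is converted (t-BuLi, Et2O, −78 °C; ZnCl2) into the alkylzinc chloride F10, which is not isolated, and Negishi coupling with F9 (Pd(dppf)Cl2, THF) gives the bis(triethylsilyl) ether dimethyl acetal of 19, F11. 1 M HCl in THF removes both silyl groups and the acetal, and the route is rejoined at 19.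

Step 9. The macrocyclic B-alkyl Suzuki coupling may give oligomers or protodeboronated material. The fallback sets out from 20 and closes the same bond by an intramolecular Heck reaction (Pd(OAc)2, Bu4NCl, K2CO3, DMF, 60 °C, high dilution). The alkenylpalladium adds to the terminal carbon of the vinyl group, and β-hydride elimination gives (2R)-2-[(1S,2E,4Z,8E,12Z)-12-(hydroxymethyl)-4,8-dimethylcyclotetradeca-2,4,8,12-tetraen-1-yl]-6-methylhept-5-en-2-ol F12. Diimide (2-nitrobenzenesulfonyl hydrazide, Et3N) then reduces only the new disubstituted olefin, the trisubstituted ones being far slower, and the route is rejoined at 22.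

Step 4. The copper-catalysed carbomagnesiation with a functionalised primary alkyl Grignard reagent and two further in-flask operations may be low-yielding. The fallback sets out from bromide 6 (as its Grignard reagent 9) and builds the olefin by syn-carbocupration of an ynoate. Methyl 4-hydroxybut-2-ynoate is silylated (Et3SiCl, imidazole) to methyl 4-[(triethylsilyl)oxy]but-2-ynoate F1. The organocopper reagent from 9 and CuBr·SMe2 (THF, −78 °C) adds syn to give methyl (2Z,6E)-10,10-dimethoxy-7-methyl-3-{[(triethylsilyl)oxy]methyl}deca-2,6-dienoate F2. i-Bu2AlH reduces it to (2Z,6E)-10,10-dimethoxy-7-methyl-3-{[(triethylsilyl)oxy]methyl}deca-2,6-dien-1-ol F3, and CBr4/PPh3/pyridine gives (2Z,6E)-1-bromo-10,10-dimethoxy-7-methyl-3-{[(triethylsilyl)oxy]methyl}deca-2,6-diene F4. Stille coupling of F4 with Bu3SnCH=CH2 (Pd(PPh3)4) rejoins the route at 13.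

Further compounds
F1 | step 4 | methyl 4-[(triethylsilyl)oxy]but-2-ynoate | CC[Si](CC)(CC)OCC#CC(=O)OC
F2 | step 4 | methyl (2Z,6E)-10,10-dimethoxy-7-methyl-3-{[(triethylsilyl)oxy]methyl}deca-2,6-dienoate | COC(=O)/C=C(\CO[Si](CC)(CC)CC)CC/C=C(\C)CCC(OC)OC
F3 | step 4 | (2Z,6E)-10,10-dimethoxy-7-methyl-3-{[(triethylsilyl)oxy]methyl}deca-2,6-dien-1-ol | OC/C=C(\CO[Si](CC)(CC)CC)CC/C=C(\C)CCC(OC)OC
F4 | step 4 | (2Z,6E)-1-bromo-10,10-dimethoxy-7-methyl-3-{[(triethylsilyl)oxy]methyl}deca-2,6-diene | BrC/C=C(\CO[Si](CC)(CC)CC)CC/C=C(\C)CCC(OC)OC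
F5 | step 7 | [(2S,3R)-3-methyl-3-(4-methylpent-3-en-1-yl)oxiran-2-yl]methanol | CC(C)=CCC[C@@]1(C)O[C@H]1CO
F6 | step 7 | (2R,3R)-2-ethenyl-3,7-dimethyloct-6-ene-1,3-diol | CC(C)=CCC[C@@](C)(O)[C@H](C=C)CO
F7 | step 7 | (3S,4R)-3-(iodomethyl)-4,8-dimethylnona-1,7-dien-4-ol | CC(C)=CCC[C@@](C)(O)[C@H](C=C)CI
F8 | step 7 | triethylsilyl ether of F7 | CC(C)=CCC[C@@](C)(O[Si](CC)(CC)CC)[C@H](C=C)CI
F9 | step 7 | triethyl{[(2Z)-3-iodo-2-[(3E)-7,7-dimethoxy-4-methylhept-3-en-1-yl]prop-2-en-1-yl]oxy}silane | CC[Si](CC)(CC)OC/C(CC/C=C(\C)CCC(OC)OC)=C\I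
F10 | step 7 | alkylzinc chloride from F8 (not isolated) | CC(C)=CCC[C@@](C)(O[Si](CC)(CC)CC)[C@H](C=C)C[Zn]Cl
F11 | step 7 | bis(triethylsilyl) ether dimethyl acetal of 19 | CC(C)=CCC[C@@](C)(O[Si](CC)(CC)CC)[C@H](C=C)C/C=C(\CO[Si](CC)(CC)CC)CC/C=C(\C)CCC(OC)OC
F12 | step 9 | (2R)-2-[(1S,2E,4Z,8E,12Z)-12-(hydroxymethyl)-4,8-dimethylcyclotetradeca-2,4,8,12-tetraen-1-yl]-6-methylhept-5-en-2-ol | CC(C)=CCC[C@@](C)(O)[C@H]1C/C=C(\CO)CC/C=C(\C)CC/C=C(/C)\C=C\1
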